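Count the reagent first.

| flask | starting material | reagent | remark | time |
|---|---|---|---|---|
| south-east | 0.090 M | 0.324 M (in portions, 2) | run made earlier; portions every 15 min |  |
| west | 0.14 M | 0.324 M (in portions, 2) | run made earlier; portions every 15 min |  |
| north | 0.18 M | 0.16 M (in portions, 2) | run made earlier; portions every 15 min |  |
| flask | 0.18 M | 0.324 M (in portions, 2) | the portions of reagent follow each other after 15 min, the first at the start | 15 h |

- south-east (time / h: starting material / %, tetra adduct / %): 2.00: 1.5, 5.3; 4.00: 0, 19.7; 6.00: 0, 32.2; 8.00: 1.2, 38.3; 10.0: 0, 45.6; 12.0: 0, 50.4; 15.0: 0, 53.4
- west (time / h: starting material / %, tetra adduct / %): 1.33: 10.8, 0.9; 2.00: 4.7, 1.2; 3.00: 1.9, 5.5; 4.00: 1.1, 6.7; 6.00: 0.7, 10.8; 10.0: 0, 12.5; 15.0: 0, 14.4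
- north (time / h: starting material / %, tetra adduct / %): 3.00: 29.8, 0; 6.00: 27.4, 0; 10.0: 29.4, 0; 12.0: 28.7, 0; 15.0: 29.1, 0.9

(readings scatter by 1 percentage point)

- the earlier runs were read with a standard deviation of 1 percentage point
- the reaction counts as stopped when no species that holds the starting material changes by six tenths of a point or more over the second half of the time

1. the state of affairs at 15 h: stopped, and by what, or still going (it is still moving / forward and back rates have come level / the reagent has run out first / all of the starting material has reacted)
2. how much of the starting material has reacted by 15 h
3. how much tetra adduct there is at 15 h, in percent of the starting material charged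
4. how much single product there is at 15 h, in percent of the starting material charged

Two amounts carry the argument: c(reagent) and c(starting material). Their ratio, the equivalents, is 1.80 in the flask. The north run has 0.889. If the first step had taken all of that, 11.1% of its starting material would remain, but the last reading shows 29.1%. So in the north run the first step did not take all of the reagent. The last readings show 14.4% tetra adduct in the west run at 2.31 equivalents and 53.4% in the south-east run at 3.60.

Our reckoning follows. A single product holds one reagent, and by its name a tetra adduct holds 4. Suppose the reagent is used up and none is lost. Each molecule carried beyond the single product then takes at most 3 more reagent. This gives the single-product ceiling: 4 minus the equivalents, divided by 3, as a share of the starting material charged. For the flask, 73.3%.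

The forecast expects the reagent has run out first, 97% reacted, 2% tetra adduct and 95% single product: “The waste seems to grow as starting material falls, so a little may survive.” Its single product stands higher than our ceiling, which supposes no reagent lost, while the forecast reckons with waste.

The flask gives the reagent has run out first, with 97.0% reacted, 4.77% tetra adduct and 42.9% single product.

    starting material + reagent → single product (k = 0.00270 M⁻¹ s⁻¹)
    reagent + single product → bis adduct (k = 8.80 × 10⁻⁴ M⁻¹ s⁻¹)
    reagent + bis adduct → triple product (k = 0.00110 M⁻¹ s⁻¹)
    reagent + triple product → tetra adduct (k = 5.40 × 10⁻⁴ M⁻¹ s⁻¹)

In the flask, reagent is the limiting reagent: 0.0091% of its charge is left at 15.0 h, against 3.0% of the charge of starting material. The flask's single product lies below the ceiling of 73.3%, and beside it stand 29.9% bis adduct and 19.4% triple product. With the flask's whole charges, the half-life of starting material in the first step alone is 0.22 h, shorter than the 0.68 h of single product in the next step alone. The neighbour flask with 0.55 M reagent has 3.06 equivalents and a ceiling of 31.5%, and its single product stands at 8.95%.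

(All runs are calculated from invented constants; scatter was added.)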